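## Retrosynthetic overview

1. Target ⇐ SnCl2 reduction of the 9,11-endoperoxide (19(R)-hydroxy-PGH2) ⇐ one cyclooxygenase-catalysed bis-dioxygenation (2 O2) of 19(R)-hydroxyarachidonic acid.
2. Ring order as in the biosynthesis: 11-peroxyl radical closes the 1,2-dioxolane (O–C9), the C8 radical then closes the cyclopentane (C8–C12), and O2 is taken up at C15. This sets C8, C9, C11, C12 and C15; C19 comes from the chiral pool.
3. 19(R)-Hydroxyarachidonic acid ⇐ saponification and fourfold cis-semihydrogenation of the skipped C20 tetrayne methyl ester.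
4. Tetrayne ⇐ one-pot double Cu-mediated coupling of 1,7-dibromohepta-2,5-diyne with methyl hex-5-ynoate and (R)-hept-6-yn-2-ol.
5. Dibromide ⇐ propargyl alcohol + 4-chlorobut-2-yn-1-ol; (R)-hept-6-yn-2-ol ⇐ (R)-propylene oxide + silylbutynyl Grignard reagent.

Assumption: ovine COX-1 with its cofactors hematin and hydroquinone is treated as a catalyst system, not a starting material, and the last step is run on a 10–50 mg scale.

## Route

Step 1
Reactants: 1 (4-bromobut-1-yn-1-yl)trimethylsilane; 2 (R)-2-methyloxirane [(R)-propylene oxide]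
Product: 5 (R)-hept-6-yn-2-ol, via Grignard reagent 3 (not isolated), via silyl alkynol 4 (not isolated)
Conditions: Mg, THF, 40 °C; CuI (10 mol %), 2, −30 → 0 °C; then MeOH, K2CO3 (0.2 equiv), rt; 1 M HCl work-up
Reagents that add atoms: none
Why: Copper-catalysed Grignard opening of the terminal epoxide is an SN2 attack at the unsubstituted CH2, so the C–O stereocentre of 2 becomes C19 (R) untouched, and methoxide-mediated protodesilylation of the alkynylsilane then frees the terminal alkyne in the same flask.

Step 2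
Reactants: 6 prop-2-yn-1-ol (propargyl alcohol); 7 4-chlorobut-2-yn-1-ol
Product: 8 hepta-2,5-diyne-1,7-diol
Conditions: CuI (1 equiv), NaI (1 equiv), K2CO3 (1.2 equiv), DMF, rt, 16 h, Ar
Reagents that add atoms: none
Why: Copper(I)-mediated alkyne–propargyl halide coupling (iodide-assisted SN2 of the copper acetylide at the propargylic carbon) gives the skipped 1,4-diyne, tolerates free hydroxyls and involves no stereocentre.

Step 3
Reactants: 8 hepta-2,5-diyne-1,7-diol
Product: 9 1,7-dibromohepta-2,5-diyne
Conditions: CBr4 (2.4 equiv), PPh3 (2.4 equiv), CH2Cl2, −20 → 0 °C; short silica plug, use at once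
Reagents that add atoms: carbon tetrabromide, BrC(Br)(Br)Br
Why: Appel reaction, in which both primary propargylic alkoxyphosphonium ions are displaced by bromide under neutral conditions that do not isomerise the base-sensitive skipped diyne.

Step 4
Reactants: 9 1,7-dibromohepta-2,5-diyne; 10 methyl hex-5-ynoate; 5 (R)-hept-6-yn-2-ol
Product: 11 methyl (19R)-19-hydroxyicosa-5,8,11,14-tetraynoate
Conditions: CuI, NaI, Cs2CO3 (3.2 equiv each), DMF, 0 °C → rt, Ar; 5 : 10 : 9 = 1.0 : 2.2 : 1.6; silica chromatography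
Reagents that add atoms: none
Why: Two copper(I)-mediated alkyne–propargyl bromide couplings on the bifunctional C7 unit run as a statistical unsymmetrical double coupling, with the cheap alkyne 10 in excess so that about two thirds of 5 ends in the cross-product, which carries one hydroxyl and is easily separated on silica from the symmetrical by-products (no hydroxyl or two); C19 is not involved.

Step 5
Reactants: 11 methyl (19R)-19-hydroxyicosa-5,8,11,14-tetraynoate
Product: 12 methyl (5Z,8Z,11Z,14Z,19R)-19-hydroxyicosa-5,8,11,14-tetraenoate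
Conditions: H2 (1 atm), P-2 Ni [Ni(OAc)2·4H2O, NaBH4], ethylenediamine, EtOH, rt, stop after 4 equiv H2; AgNO3–silica
Reagents that add atoms: none
Why: cis-Semihydrogenation (syn delivery of H2 on the ethylenediamine-poisoned nickel boride surface) turns each of the four alkynes into a Z-alkene and stops there, leaving the ester, the alcohol and C19 unchanged.

Step 6
Reactants: 12 methyl (5Z,8Z,11Z,14Z,19R)-19-hydroxyicosa-5,8,11,14-tetraenoate
Product: 13 (5Z,8Z,11Z,14Z,19R)-19-hydroxyicosa-5,8,11,14-tetraenoic acid [19(R)-hydroxyarachidonic acid]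
Conditions: LiOH (3 equiv), THF/H2O 3:1, rt, Ar; 1 M HCl to pH 4, 0 °C
Reagents that add atoms: lithium hydroxide, [Li+].[OH-]
Why: Saponification (BAc2 ester hydrolysis) at room temperature under argon leaves the skipped Z-tetraene and the C19 carbinol intact and gives the free acid that the enzyme needs.

Step 7
Reactants: 13 (5Z,8Z,11Z,14Z,19R)-19-hydroxyicosa-5,8,11,14-tetraenoic acid
Product: 16 19(R)-hydroxy-PGF2α (target), via 19(R)-hydroxy-PGG2 14 (not isolated), via 19(R)-hydroxy-PGH2 15 (not isolated)
Conditions: ovine COX-1 (ram seminal vesicle), hematin (2 µM), hydroquinone (0.5 mM), O2-saturated 0.1 M Tris-HCl pH 8, 13 at 100 µM, 30 °C, 3 min; then SnCl2 (excess), EtOH/1 M HCl, 0 °C, 10 min; EtOAc extraction at pH 3, RP-HPLC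
Reagents that add atoms: dioxygen, O=O (two molecules)
Why: Proposed new method: 13 should bind in the cyclooxygenase channel like arachidonic acid (its 20-hydroxy analogue is a known COX substrate), where the Tyr385 radical removes the 13-pro-S hydrogen, O2 adds at C11 (R), the 11-peroxyl radical closes the dioxolane by 5-exo attack on C9, the C8 radical closes the cyclopentane by 5-exo attack on C12 with the enzyme holding the two chains trans, and a second O2 adds at C15 (S) to give 14; the peroxidase site reduces the 15-hydroperoxide to 15 with hydroquinone (re-formed in the SnCl2 quench), and SnCl2 cleaves only the O–O bond so both ring hydroxyls stay cis (9α,11α); the closest known reactions are the COX conversion of arachidonic acid into PGG2/PGH2 and the SnCl2 reduction of PGH2 to PGF2α.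

## Compound list

1 | (4-bromobut-1-yn-1-yl)trimethylsilane | C[Si](C)(C)C#CCCBr | starting material
2 | (R)-2-methyloxirane | C[C@@H]1CO1 | starting material
3 | [4-(trimethylsilyl)but-3-yn-1-yl]magnesium bromide | C[Si](C)(C)C#CCC[Mg]Br | intermediate
4 | (R)-7-(trimethylsilyl)hept-6-yn-2-ol | C[C@@H](O)CCCC#C[Si](C)(C)C | intermediate
5 | (R)-hept-6-yn-2-ol | C[C@@H](O)CCCC#C | intermediate
6 | prop-2-yn-1-ol | C#CCO | starting material
7 | 4-chlorobut-2-yn-1-ol | OCC#CCCl | starting material
8 | hepta-2,5-diyne-1,7-diol | OCC#CCC#CCO | intermediate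
9 | 1,7-dibromohepta-2,5-diyne | BrCC#CCC#CCBr | intermediate
10 | methyl hex-5-ynoate | C#CCCCC(=O)OC | starting material
11 | methyl (19R)-19-hydroxyicosa-5,8,11,14-tetraynoate | C[C@@H](O)CCCC#CCC#CCC#CCC#CCCCC(=O)OC | intermediate
12 | methyl (5Z,8Z,11Z,14Z,19R)-19-hydroxyicosa-5,8,11,14-tetraenoate | C[C@@H](O)CCC/C=C\C/C=C\C/C=C\C/C=C\CCCC(=O)OC | intermediate
13 | (5Z,8Z,11Z,14Z,19R)-19-hydroxyicosa-5,8,11,14-tetraenoic acid | C[C@@H](O)CCC/C=C\C/C=C\C/C=C\C/C=C\CCCC(=O)O | intermediate
14 | (5Z,13E,15S,19R)-9α,11α-epidioxy-15-hydroperoxy-19-hydroxyprosta-5,13-dien-1-oic acid [19(R)-hydroxy-PGG2] | C[C@@H](O)CCC[C@H](OO)/C=C/[C@@H]1[C@@H](C/C=C\CCCC(=O)O)[C@@H](O2)C[C@H]1O2 | intermediate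
15 | (5Z,13E,15S,19R)-9α,11α-epidioxy-15,19-dihydroxyprosta-5,13-dien-1-oic acid [19(R)-hydroxy-PGH2] | C[C@@H](O)CCC[C@H](O)/C=C/[C@@H]1[C@@H](C/C=C\CCCC(=O)O)[C@@H](O2)C[C@H]1O2 | intermediate
16 | (5Z,9α,11α,13E,15S,19R)-9,11,15,19-tetrahydroxyprosta-5,13-dien-1-oic acid [19(R)-hydroxy-PGF2α] | C[C@@H](O)CCC[C@H](O)/C=C/[C@@H]1[C@@H](C/C=C\CCCC(=O)O)[C@@H](O)C[C@H]1O | target

## Step count and risks

Total step count: 7. Longest linear sequence: 6 (steps 2, 3, 4, 5, 6, 7).

**Step 7 (most likely to fail).** The free ω-1 hydroxyl may bind poorly in the hydrophobic end of the cyclooxygenase channel, giving low turnover or mainly mono-oxygenated acids. The fallback sets out from 13 and comes back at 16. Acetylate 13 (Ac2O, pyridine, DMAP; aqueous NaHCO3 work-up, then pH 4) to (5Z,8Z,11Z,14Z,19R)-19-acetoxyicosa-5,8,11,14-tetraenoic acid F1, whose chain end is non-polar like that of arachidonic acid. Incubate F1 with recombinant human COX-2 (the isoform with the wider channel), hematin, hydroquinone and O2; this passes through 19(R)-acetoxy-PGG2 F2 and 19(R)-acetoxy-PGH2 F3, neither isolated. The SnCl2 quench gives 19(R)-acetoxy-PGF2α F4. Methanolysis of the acetate (K2CO3, MeOH, rt), which the triol acid tolerates, delivers 16.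

**Step 5.** Four adjacent skipped alkynes can give over-reduced or partly reduced material that is hard to separate. The fallback sets out from 8 and comes back at 12, splitting the reduction into two easier halves and changing the coupling electrophile from propargylic to allylic. Semihydrogenate the diol 8 (Lindlar Pd, quinoline, H2, MeOH) to (2Z,5Z)-hepta-2,5-diene-1,7-diol F5, which is polar and easy to purify. Convert F5 with CBr4/PPh3 into (2Z,5Z)-1,7-dibromohepta-2,5-diene F6. Run the same one-pot double copper coupling with 10 and 5 (CuI, NaI, Cs2CO3, DMF; SN2 at the primary allylic carbons with retention of Z geometry) to obtain methyl (8Z,11Z,19R)-19-hydroxyicosa-8,11-dien-5,14-diynoate F7. Only two non-adjacent alkynes remain, and P-2 Ni/H2/ethylenediamine reduces them to 12.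

**Step 4.** The statistical double coupling may give too little cross-product, or mixtures with mono-coupled bromides. The fallback sets out from 9 and 10 and comes back at 11, replacing the one-pot statistical coupling by a directed two-stage sequence. Add 10 (1 equiv) slowly to a threefold excess of 9 (CuI, NaI, Cs2CO3, DMF, 0 °C) and isolate methyl 13-bromotrideca-5,8,11-triynoate F8, recovering unreacted 9. Then couple F8 with 5 (1 equiv) under the same copper conditions to give 11, so the chiral alkyne is used only in a clean final coupling.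

## Further compounds

F1 | step 7 | (5Z,8Z,11Z,14Z,19R)-19-acetoxyicosa-5,8,11,14-tetraenoic acid | C[C@@H](OC(C)=O)CCC/C=C\C/C=C\C/C=C\C/C=C\CCCC(=O)O
F2 | step 7 | 19(R)-acetoxy-PGG2 [(5Z,13E,15S,19R)-19-acetoxy-9α,11α-epidioxy-15-hydroperoxyprosta-5,13-dien-1-oic acid] | C[C@@H](OC(C)=O)CCC[C@H](OO)/C=C/[C@@H]1[C@@H](C/C=C\CCCC(=O)O)[C@@H](O2)C[C@H]1O2
F3 | step 7 | 19(R)-acetoxy-PGH2 [(5Z,13E,15S,19R)-19-acetoxy-9α,11α-epidioxy-15-hydroxyprosta-5,13-dien-1-oic acid] | C[C@@H](OC(C)=O)CCC[C@H](O)/C=C/[C@@H]1[C@@H](C/C=C\CCCC(=O)O)[C@@H](O2)C[C@H]1O2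
F4 | step 7 | 19(R)-acetoxy-PGF2α [(5Z,9α,11α,13E,15S,19R)-19-acetoxy-9,11,15-trihydroxyprosta-5,13-dien-1-oic acid] | C[C@@H](OC(C)=O)CCC[C@H](O)/C=C/[C@@H]1[C@@H](C/C=C\CCCC(=O)O)[C@@H](O)C[C@H]1O
F5 | step 5 | (2Z,5Z)-hepta-2,5-diene-1,7-diol | OC/C=C\C/C=C\CO
F6 | step 5 | (2Z,5Z)-1,7-dibromohepta-2,5-diene | BrC/C=C\C/C=C\CBr
F7 | step 5 | methyl (8Z,11Z,19R)-19-hydroxyicosa-8,11-dien-5,14-diynoate | C[C@@H](O)CCCC#CC/C=C\C/C=C\CC#CCCCC(=O)OC
F8 | step 4 | methyl 13-bromotrideca-5,8,11-triynoate | BrCC#CCC#CCC#CCCCC(=O)OC
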